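The numbers in the tables stem from a simulated flask with made-up constants; scatter was added.

Suppose each X is made from one G and one J. We work from these flasks and readings:

| flask | G | J | Z | D | remark | time |
|---|---|---|---|---|---|---|
| green | 19 mM | 25.2 mM | 2.8 mM | 28 mM | run made earlier |  |
| noon | 28 mM | 25.2 mM | 2.80 mM | 15.0 mM |  | 6.0 h |
| spring | 28 mM | 25.2 mM | 2.80 mM | 28.0 mM |  | 6.0 h |
| dawn | 28 mM | 100 mM | 1.00 mM | 28.0 mM |  | 6.0 h |
| midnight | 28 mM | 25.2 mM | 6.00 mM | 28.0 mM |  | 6.0 h |
| dusk | 28 mM | 40.0 mM | 2.80 mM | 28.0 mM |  | 6.0 h |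

green run (percent of the G charged): time / min: X / % = 6.00: 4.0; 10.0: 7.0; 15.0: 8.0; 25.0: 12.0; 40.0: 18.9; 80.0: 30.2

(readings scatter by 1 percentage point)

- all flasks from highest to lowest amount of X, in percent of the G charged, at 6.0 h (noon / spring / dawn / midnight / dusk)
- the amount of X, in percent of the G charged of the flask you put first, at 6.0 h
- the amount of X, in percent of the G charged of the flask you put last, at 6.0 h

- no earlier run changes the charge of D; that part of a forecast is a guess

Divide the rate at which G goes by the rate at which J goes. The ratio is one, time drops out, and the difference J − G stays at its charged value. The second-order law then has a closed form. The last green reading gives the rate constant k = 2.04 × 10⁻⁴ mM⁻¹ min⁻¹. With this k, our reckoning for green gives 17.4% at 40.0 min, against the reading of 18.9%, with a scatter of 1 percentage point.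

Now define Θ = k(J − G)t, with J and G the charges. In words, Θ is the natural logarithm of how far the ratio of J to G has grown above its charged value; for dawn, Θ = 5.29. The fraction of G turned into X is J(e^Θ − 1)/(Je^Θ − G). With a negative Θ, J is the limiting reagent of this pairing.

Dawn gives 99.6%. Dusk has Θ = 0.881 and gives 82.5%. Spring has Θ = −0.206 and gives 62.6%.

Was one number enough? No. Noon and midnight share spring's Θ. Z and D do not enter Θ, and the green run never varied them. So we commit to dawn, then dusk, then a three-way tie.

The forecast breaks that tie with dawn > dusk > spring > midnight > noon, putting 97% against our 99.6% and 50% against our 62.6%, and says “Z probably competes weakly for G, but the run cannot prove this”.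

The flasks give dawn > dusk > noon > spring > midnight, with 94.3% in dawn and 49.2% in midnight.

    G + J → X (k = 0.00410 M⁻¹ s⁻¹)
    J + Z → Q (k = 0.0910 M⁻¹ s⁻¹)
    2 J → E (k = 1.80 × 10⁻⁴ M⁻¹ s⁻¹)
    G + D → L (k = 6.60 × 10⁻⁴ M⁻¹ s⁻¹)

Dawn's Θ of 5.29 gave us 99.6% of X, and dawn holds 94.3% of X and 5.36% of L. The neighbour is dawn with 110 mM of D instead of 28.0 mM. Its J and G charges match dawn's and D is not in Θ, so the reckoning again gives 5.29 and 99.6% of X. The neighbour keeps 0.10% of its G and 46% of its J. Its L reaches 17.8%, and its X stands at 82.1%.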